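## Conventions and remarks

- Atom labels C1–O34 follow the order of the heavy atoms in the SMILES string of the target. "Upper face" of ring A is the face that carries the C1 methyl group in the target.
- Remark on the chemistry: (R)-4-benzyl-3-propanoyl-1,3-oxazolidin-2-one (3) is taken as a purchased material.
- Remark on the chemistry: C2 is carried through the key step with its methyl group trans to O4 and is inverted afterwards (step 8). The reason is set out under the key disconnection.

## Analysis of the target

Chermebilaene B (38) is built on a cyclohexane, ring A (C2, C3, C5, C6, C11, C18), with two spiro junctions. C11 carries a δ-lactone (C11, C12, C13, C14, O16, C17), and C18 carries a tetrahydrofuran (C18, C19, C20, C31, O34) that is one wall of a cage. The cage is completed by a tetrahydropyran (C20, C22, C24, C33, O32, C31), a dioxolane (C28, O30, C31, O32, C33) and a γ-lactone (C24, C25, O27, C28, C33); these meet at the orthoester carbon C31 and the ketal carbon C28. There are eleven stereocentres: C2, C3, C6, C11 and C18 on ring A, the independent centres C20, C22, C24 and C33 in the cage, and C28 and C31, which are fixed by ring fusion once the others are set. On ring A the C1 methyl, O4, C7, C17 and O34 all lie on one face, so in the chair with C7 equatorial the C1 methyl and C17 are syn-axial and C2 sits in its less stable configuration. In the cage, C21, C23 and C25 lie on the same face of the pyran as the O30–C28 bridge. The sensitive groups are the orthoester and the acylal-type ketal lactone (acid, hydride), the δ-lactone with its acidic C13 methylene, and the tertiary C7 alcohol. The hard points are the vicinal fully substituted C11 and C18, the quaternary C20 next to C22, the cage closure, and telling apart five carbons at carbonyl level (C14, C17, C25, C28, C31). The strategy rests on one feature: C11 lies between C18 (a ketone in a precursor) and C17 (carboxyl level), and C6 bears the oxygenated tertiary carbon C7. A C11 radical of a β-keto ester can therefore add to a C6=C7 alkene, and the C17 ester oxygen can capture the cation left at C7 and become O10.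

## Retrosynthetic reasoning

**38 to 37.** Only the O–Si bonds at O4 and O10 are cut. The two silyl ethers are chosen so that one buffered fluoride treatment removes both without touching the orthoester or the lactones.

**37 to 35 and 34.** The δ-lactone is cut at the C14 oxidation level to the 1,5-diol 35, and this to the bis(benzyl ether) 34. The lactone is formed last because its C13 methylene would compete with C20 and C24 in the two enolate steps. Forward, the unhindered C14 hydroxyl must be oxidised ahead of the neopentyl C17 hydroxyl, so that the carbonyl ends at C14.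

**34 to 31.** The three cage bonds O32–C31, O30–C28 and O27–C28 are cut together. All three are additions of hydroxyl groups to carbonyl carbons, so the cage reduces to the spiro lactone 31, which carries a C33 hydroxyl, a C28 methyl ketone and a C25 methyl ester. Forward, the closure has to be driven by loss of methanol, and it can only occur if C20, C22, C24 and C33 are already correct.

**31 to 29 and 26 + 27.** The ketone at C28 is masked as the alkene of 29, and the C24–C33 bond is cut as an aldol reaction between the ester 26 and methacrolein 27. Cutting here puts both new centres under the control of C22 (allylic strain) and of a chair transition state. In 26 the ester is the only enolisable carbonyl.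

**26 to 23 + 24.** The C20–C22 bond is cut as a Michael addition of the enolate of the α-methyl spiro lactone 23 to methyl crotonate 24. The methyl group is placed on C20 first and the chain second, because the incoming group takes the face away from the C11 chain, and in the target that group is C22.

**23 to 22, 20 and 18.** The lactone carbonyl C31 is taken back to the terminal carbon of the 2-methylallyl group of 18 (hydroboration, then oxidative lactonisation of the 1,4-diol 20). C31 is brought in at the alkene level because it has to pass the hydride reduction that precedes it.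

**18 to 17 and 16.** The C17–O bond of the primary alcohol is traced back to the γ-lactone of 16. Reduction releases O10–H and C17–OH at once, and C17–OH is capped as a benzyl ether so that it shares the fate of O-benzyl at C14.

**16 to 14 + 15.** The C18–C19 bond is cut as the addition of the allylmetal from 15 to the ketone 14. This is done before the lactone reduction, so that the ketone is consumed and no C18 carbinol has to be reoxidised. The lower face of 14 is the only open one, which gives C18 in the target configuration.

**14 to 12.** The C2 centre is inverted by kinetic protonation of the enolate of 12. C2 is the only enolisable position and it is protonated on the convex face.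

**12 to 11 (key disconnection).** The C6–C11 and C7–O10 bonds are cut: ring A and the cis-fused γ-lactone arise from the unsaturated α-substituted β-keto ester 11 by oxidative radical cyclisation with lactone termination. It is tempting to carry C2 in its final configuration. That is not done, because the productive chair would then need the C1 methyl axial and syn to the C17 ester, and the chair with the silyloxy group axial, which leads to the wrong configuration at C6 and C11, would compete. With the methyl trans to O4, both ring substituents are equatorial in the productive chair.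

**11 to 9 + 10, 9 to 7 + 8, 7 to 5, 5 to 3 + 2, 2 to 1.** The C11–C12 bond is cut as an alkylation of β-keto ester 9 with bromide 10. The C11–C18 bond is cut as acylation of the enolate of 8 by Weinreb amide 7. The C2–C3 bond is cut as a syn-aldol reaction of imide 3 with aldehyde 2, which comes from alcohol 1. The aldol sets C3, the centre that steers everything on ring A.

## Alternatives that were turned down

**Alternative 1: alkoxy-radical hydrogen transfer to oxidise C31.** The disconnection is C31–O34: the tetrahydrofuran is closed last onto a preformed methyl pyranoside. Forward, an O34-centred radical at the C18 tertiary alcohol would abstract the anomeric hydrogen at C31 through a six-membered transition state. The C31 radical would be oxidised, and O34 would add to give the mixed methyl orthoester A1.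
- For: the orthoester C–O bond is made irreversibly under non-acidic conditions from a robust acetal, and C31 stays at a low oxidation level through hydride and enolate steps. On this point it is stronger than the chosen route, whose cage closure (step 18) depends on equilibria.
- Against: a tertiary alkoxyl radical at C18, flanked by the quaternary C11, is prone to β-scission of C18–C11 or C18–C19 in competition with hydrogen transfer. A1 still has a methoxy group at C31, an open tert-butyl ester and a free methyl ketone, so the dioxolane and the γ-lactone must still be closed by acid-mediated exchange. The substrate needs a neopentyl C19 nucleophile carrying the whole pyranoside to be joined to the hindered C18 ketone.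
- Comparison: it is an endgame tactic and says nothing about ring A, C11 or O10. The chosen strategy makes ring A, C11 and the C7–O10 bond in one step, and joins C19 to C18 with an allylmetal, which is the class of nucleophile best suited to a hindered ketone.

**Alternative 2: iminium-catalysed Michael–aldol annulation.** The disconnections are C6–C11 and C2=C3. Forward, an α-substituted β-keto ester would add to a γ-silyloxy enal under a prolinol-type secondary amine catalyst, and the ketone α-carbon C2 would condense with the aldehyde to give cyclohexenone A2.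
- For: two simple achiral fragments, catalyst control of the absolute configuration at C6, and O10 already in place. In step count to ring A and in the source of absolute configuration it is stronger than the chosen route.
- Against: the enal β-carbon C6 carries the fully substituted C7, and the nucleophile is a tetrasubstituted carbon, so the Michael step joins two very hindered centres; control of the quaternary C11 in such additions is usually weak. A2 has neither O4 nor the C2 stereocentre: the all-cis C2/C3 array, with an axial methyl, would have to be made on the enone against the thermodynamic preference. The C17 ester must still be reduced next to the C18 ketone.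
- Comparison: the chosen route takes C3 from a reliable aldol reaction, uses it to set C6 and C11 in a chair with all substituents equatorial, and obtains O10 and the masked C17 in the same step.

**Alternative 3: radical–polar crossover annulation ending in the orthoester.** The disconnections are C19–C20, C18–O34 and C31–O30. Forward, a C20 radical from a brominated bicyclic lactone half would add to an exocyclic C18=C19 methylene on ring A. The C18 radical would be oxidised, the lactone carbonyl oxygen would close the tetrahydrofuran, and the C28 hydroxyl would close the dioxolane, giving A3, which has the structure of compound 37.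
- For: it is the most convergent plan, forming three bonds and two rings in one operation, and it makes the orthoester through a cation rather than an equilibrium. On both points it is stronger than the chosen route.
- Against: at C18 the carbon arrives first and the oxygen second. The oxygen would add to the C18 cation on the open lower face, whereas the target has O34 on the crowded upper face next to the axial C1 methyl and C17. C20 is set in an intermolecular radical addition with no clear control. The lactone half, with four stereocentres, and the methylenation of a hindered ketone are additional work.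
- Comparison: in the chosen route the carbon nucleophile takes the lower face of the C18 ketone and leaves O34 on the upper face, and each cage stereocentre is set in a separate step with a transition-state model.

Key step: step 7

## Route

**Step 1**
Reactants: 1 4-methylpent-3-en-1-ol
Product: 2 4-methylpent-3-enal
Conditions: Dess–Martin periodinane, NaHCO3, CH2Cl2, 0 °C → rt; used crude
Reagents that add atoms: none
Why: Dess–Martin oxidation of a primary alcohol under buffered, non-basic conditions; the β,γ-unsaturated aldehyde is not exposed to base or heat that would move the double bond into conjugation.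

**Step 2**
Reactants: 3 (R)-4-benzyl-3-propanoyl-1,3-oxazolidin-2-one; 2 4-methylpent-3-enal
Product: 5 (R)-4-benzyl-3-[(2R,3S)-3-hydroxy-2,6-dimethylhept-5-enoyl]-1,3-oxazolidin-2-one, via dibutylboron (Z)-enolate 4 (not isolated)
Conditions: Bu2BOTf, i-Pr2NEt, CH2Cl2, −78 → 0 °C; then 2, −78 → 0 °C; pH 7 buffer, MeOH, H2O2
Reagents that add atoms: none
Why: Evans syn-aldol reaction through the (Z)-boron enolate 4 and a Zimmerman–Traxler chair; the (R)-benzyl auxiliary sets C3 as S (the centre that later steers ring A) and C2 as R, which places the methyl trans to O4 on the future ring by design.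

**Step 3**
Reactants: 5 (R)-4-benzyl-3-[(2R,3S)-3-hydroxy-2,6-dimethylhept-5-enoyl]-1,3-oxazolidin-2-one
Product: 6 (2R,3S)-3-hydroxy-N-methoxy-N,2,6-trimethylhept-5-enamide
Conditions: MeNH(OMe)·HCl, AlMe3, CH2Cl2, −10 → 0 °C
Reagents that add atoms: N,O-dimethylhydroxylamine hydrochloride, CNOC.Cl
Why: Aluminium amide transamination of a β-hydroxy N-acyl oxazolidinone to the Weinreb amide; the free hydroxyl directs attack to the exocyclic carbonyl and no epimerisation at C2 is expected.

**Step 4**
Reactants: 6 (2R,3S)-3-hydroxy-N-methoxy-N,2,6-trimethylhept-5-enamide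
Product: 7 (2R,3S)-3-[(tert-butyldimethylsilyl)oxy]-N-methoxy-N,2,6-trimethylhept-5-enamide
Conditions: TBSOTf, 2,6-lutidine, CH2Cl2, −78 → 0 °C
Reagents that add atoms: tert-butyldimethylsilyl trifluoromethanesulfonate, CC(C)(C)[Si](C)(C)OS(=O)(=O)C(F)(F)F
Why: Silylation of a secondary alcohol with a silyl triflate and a hindered base; the Weinreb amide and the alkene are inert.

**Step 5**
Reactants: 7 (2R,3S)-3-[(tert-butyldimethylsilyl)oxy]-N-methoxy-N,2,6-trimethylhept-5-enamide; 8 methyl acetate
Product: 9 methyl (4R,5S)-5-[(tert-butyldimethylsilyl)oxy]-4,8-dimethyl-3-oxonon-7-enoate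
Conditions: 8, LiN(i-Pr)2, THF, −78 °C; then 7, −78 → −20 °C; aq. NH4Cl
Reagents that add atoms: none
Why: Claisen-type acylation of the lithium enolate of 8 by the Weinreb amide; the chelated tetrahedral adduct prevents double addition, and the β-keto ester is formed as its enolate, which shields C2 from epimerisation.

**Step 6**
Reactants: 9 methyl (4R,5S)-5-[(tert-butyldimethylsilyl)oxy]-4,8-dimethyl-3-oxonon-7-enoate; 10 benzyl 3-bromopropyl ether
Product: 11 methyl (4R,5S)-2-[3-(benzyloxy)propyl]-5-[(tert-butyldimethylsilyl)oxy]-4,8-dimethyl-3-oxonon-7-enoate (both epimers at C11)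
Conditions: K2CO3, NaI (cat.), acetone, reflux
Reagents that add atoms: none
Why: C-alkylation of a β-keto ester with a primary bromide under iodide catalysis; deprotonation occurs at C11 between the carbonyls, so C2 is untouched, and the configuration at C11 is irrelevant because it becomes a radical in step 7.

**Step 7 (key step)**
Reactants: 11 methyl (4R,5S)-2-[3-(benzyloxy)propyl]-5-[(tert-butyldimethylsilyl)oxy]-4,8-dimethyl-3-oxonon-7-enoate
Product: 12 (3aR,5S,6R,7aR)-7a-[3-(benzyloxy)propyl]-5-[(tert-butyldimethylsilyl)oxy]-3,3,6-trimethylhexahydro-2-benzofuran-1,7-dione (cis-fused keto lactone; C1 methyl trans to O4)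
Conditions: Mn(OAc)3·2H2O (2.2 equiv), AcOH, 50 °C, N2
Reagents that add atoms: none
Why: Mn(OAc)3 (trivalent manganese) forms the manganese enolate of the β-keto ester and from it the C11 radical, which adds 6-exo-trig to C6 of the trisubstituted alkene (ring A); the tertiary C7 radical is oxidised by the second equivalent to the cation, and the carbonyl oxygen of the C17 ester closes on it in a 5-exo mode, the methyl group leaving as methyl acetate (γ-lactone). The closest known reaction type is the Mn(OAc)3-mediated oxidative free-radical cyclisation of unsaturated α-substituted β-keto esters with lactone termination at a tertiary cation. C6 is set in a chair transition state in which the C3 silyloxy group, the C2 methyl group and the alkene are all equatorial, so C7 ends cis to O4; the competing chair would need both ring substituents axial. C11 is set by the ester lying pseudo-axial on the side of C2, with its carbonyl antiparallel to the ketone and the larger chain equatorial, which puts C17 cis to C7; the other C11 epimer cannot lactonise and would leave as alkene or acetate by-products, so lactone formation selects the required C6/C11 pair. The selectivity the step needs is face selectivity with respect to C3, and the trans C2/C3 arrangement secures it: with the final C2 configuration the methyl would be axial and syn to the ester in the productive chair. The product has no C–H between two carbonyls and is not oxidised further.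

**Step 8**
Reactants: 12 (3aR,5S,6R,7aR)-keto lactone
Product: 14 (3aR,5S,6S,7aR)-7a-[3-(benzyloxy)propyl]-5-[(tert-butyldimethylsilyl)oxy]-3,3,6-trimethylhexahydro-2-benzofuran-1,7-dione (C1 methyl cis to O4), via lithium enolate 13 (not isolated)
Conditions: LiN(i-Pr)2, THF, −78 → −40 °C; then 2,6-di-tert-butyl-4-methylphenol, −78 °C; aq. NH4Cl; used at once
Reagents that add atoms: none
Why: Kinetic protonation of a ketone enolate: C2 is the only enolisable position (C11 is quaternary), and the bulky proton donor reaches C2 from the convex lower face, opposite the cis-fused lactone and the syn-axial C17, which leaves the methyl on the upper face as in the target. The product is the less stable epimer and is not stored or exposed to acid or base.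

**Step 9**
Reactants: 14 (3aR,5S,6S,7aR)-keto lactone; 15 3-bromo-2-methylprop-1-ene
Product: 16 tertiary alcohol: keto group of 14 replaced by C18(OH)–CH2–C(CH3)=CH2, O34 on the upper face
Conditions: Zn dust, THF, 0 °C → rt; aq. NH4Cl
Reagents that add atoms: none
Why: Barbier-type allylation: the allylzinc reagent adds to ketones but not to lactones and is not basic enough to enolise C2. Attack on the lower face, away from the axial C1 methyl and C17, puts C19 axial and O34 on the upper face, which is the C18 configuration of the target.

**Step 10**
Reactants: 16 tertiary alcohol with γ-lactone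
Product: 17 triol: C11 bears CH2OH (C17) and the benzyloxypropyl chain, C6 bears C(CH3)2OH, C18 bears OH and the 2-methylallyl group
Conditions: LiAlH4, THF, 0 °C → rt
Reagents that add atoms: none
Why: Hydride reduction of the γ-lactone to the diol releases O10–H and C17–OH; the ketone has already been converted, so no second carbinol arises, and the silyl ether, benzyl ether and alkene are inert.

**Step 11**
Reactants: 17 triol
Product: 18 C17 benzyl ether of 17
Conditions: NaH, BnBr, Bu4NI (cat.), THF/DMF, 0 °C → rt
Reagents that add atoms: benzyl bromide, BrCc1ccccc1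
Why: Williamson etherification; the primary neopentyl alkoxide is alkylated far faster than the two tertiary alkoxides, so C17–OH is capped before any oxidation is carried out.

**Step 12**
Reactants: 18 C17 benzyl ether
Product: 20 diol: C18 bears OH and CH2–CH(CH3)–CH2OH (C20 as a mixture of epimers), via B-alkyl-9-borabicyclo[3.3.1]nonane 19 (not isolated)
Conditions: 9-BBN, THF, rt → 50 °C; then NaOH, H2O2, 0 °C → rt
Reagents that add atoms: hydrogen peroxide, OO
Why: Anti-Markovnikov hydroboration of the 1,1-disubstituted alkene and oxidation of the borane to the primary alcohol; the new centre C20 is formed as a mixture, which does not matter because it is enolised in step 15.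

**Step 13**
Reactants: 20 diol
Product: 22 α-methyl spiro γ-lactone (C18–O34–C31(=O)–C20H(CH3)–C19; C7–OH free), via spiro lactol 21 (not isolated)
Conditions: TEMPO (cat.), PhI(OAc)2, CH2Cl2, rt
Reagents that add atoms: none
Why: Nitroxyl-catalysed oxidative lactonisation of a 1,4-diol: the primary alcohol is oxidised, the aldehyde closes with the tertiary C18 hydroxyl to the lactol, and this is oxidised to the γ-lactone; the tertiary C7 hydroxyl and the ethers are untouched.

**Step 14**
Reactants: 22 α-methyl spiro γ-lactone
Product: 23 C7 triethylsilyl ether of 22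
Conditions: TESOTf, 2,6-lutidine, CH2Cl2, −78 → 0 °C
Reagents that add atoms: triethylsilyl trifluoromethanesulfonate, CC[Si](CC)(CC)OS(=O)(=O)C(F)(F)F
Why: Silylation of the tertiary alcohol with a silyl triflate; this removes the last acidic hydroxyl before the two enolate steps.

**Step 15**
Reactants: 23 silyl-protected α-methyl spiro γ-lactone; 24 methyl (E)-but-2-enoate
Product: 26 Michael adduct: C20 bears CH3 (cis to C11) and CH(CH3)–CH2–CO2Me, via lithium enolate 25 (not isolated)
Conditions: LiN(i-Pr)2, THF, −78 °C; then 24, −78 °C; aq. NH4Cl
Reagents that add atoms: none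
Why: Michael addition of a lactone enolate to an (E)-enoate; the lactone is the only enolisable carbonyl. The enoate approaches C20 on the face next to C2–H, away from the equatorial C12 chain on C11, so C21 ends cis to C11. In the chelated eight-membered transition state of lithium enolates with (E)-enoates, the enoate carbonyl sits over the enolate oxygen and the C23 methyl points away from C31, which corresponds to the C22 configuration of the target.

**Step 16**
Reactants: 26 Michael adduct; 27 2-methylprop-2-enal
Product: 29 anti-aldol adduct: C24 bears CO2Me and CH(OH)–C(CH3)=CH2, via dicyclohexylboron (E)-enolate 28 (not isolated)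
Conditions: (c-C6H11)2BOTf, Et3N, CH2Cl2, −78 °C; then 27, −78 → 0 °C; pH 7 buffer, MeOH, H2O2
Reagents that add atoms: none
Why: Boron-mediated anti-aldol reaction of an ester: soft enolisation gives the (E)-enolate, and the ester is the only enolisable carbonyl. The aldehyde adds to the face of C24 opposite C20, with C22–H eclipsing the enolate (allylic 1,3-strain), and the chair transition state places O32 anti to C22, as the cage requires.

**Step 17**
Reactants: 29 anti-aldol adduct
Product: 31 ketol: C33 hydroxyl next to the C28 methyl ketone, via ozonide 30 (not isolated)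
Conditions: O3, CH2Cl2, −78 °C; then Me2S, −78 °C → rt
Reagents that add atoms: ozone, [O-][O+]=O
Why: Ozonolysis of the 1,1-disubstituted alkene and reductive work-up unmask the C28 methyl ketone; there is no other alkene, and the benzyl ethers survive at −78 °C when ozone is stopped at the end point.

**Step 18**
Reactants: 31 ketol
Product: 34 cage bis(benzyl ether), via hemiorthoester 32 (not isolated), via hydroxy ketal 33 (not isolated)
Conditions: camphorsulfonic acid (cat.), toluene, 4 Å molecular sieves, 60 °C
Reagents that add atoms: none
Why: Acid-catalysed intramolecular orthoesterification, ketalisation and lactonisation: O32–H adds to the lactone carbonyl C31, the new C31 hydroxyl adds to the C28 ketone, and the C28 hydroxyl closes onto the C25 ester with loss of methanol, which the sieves remove so that the last step pulls the equilibria forward. C28 and C31 are fixed by ring fusion, and only the C20, C22, C24 and C33 configurations set earlier allow the cage to close.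

**Step 19**
Reactants: 34 cage bis(benzyl ether)
Product: 35 cage diol: C11 bears CH2OH and CH2CH2CH2OH
Conditions: H2 (1 atm), Pd(OH)2/C, EtOAc, rt
Reagents that add atoms: none
Why: Hydrogenolysis of both benzyl ethers under neutral conditions; the orthoester, ketal lactone and silyl ethers are stable to it.

**Step 20**
Reactants: 35 cage diol
Product: 37 3-O-TBS 7-O-TES ether of chermebilaene B, via δ-lactol 36 (not isolated)
Conditions: TEMPO (cat.), PhI(OAc)2, CH2Cl2, rt
Reagents that add atoms: none
Why: Nitroxyl-catalysed oxidative lactonisation of a 1,5-diol; the unhindered C14 hydroxyl is oxidised much faster than the neopentyl C17 hydroxyl, the aldehyde is captured by C17–OH as the lactol, and this is oxidised to the δ-lactone with the carbonyl at C14.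

**Step 21**
Reactants: 37 3-O-TBS 7-O-TES ether of chermebilaene B
Product: 38 chermebilaene B
Conditions: HF·pyridine, pyridine, THF, 0 °C → rt
Reagents that add atoms: none
Why: Fluoride-mediated cleavage of the secondary TBS ether and the tertiary TES ether in a pyridine-buffered medium that should leave the orthoester, the ketal lactone and the δ-lactone intact.

## Compound list

1 | 4-methylpent-3-en-1-ol | CC(C)=CCCO | starting material
2 | 4-methylpent-3-enal | CC(C)=CCC=O | intermediate
3 | (R)-4-benzyl-3-propanoyl-1,3-oxazolidin-2-one | CCC(=O)N1[C@H](Cc2ccccc2)COC1=O | starting material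
4 | dibutylboron (Z)-enolate of 3 | C/C=C(\OB(CCCC)CCCC)N1[C@H](Cc2ccccc2)COC1=O | intermediate (not isolated)
5 | (R)-4-benzyl-3-[(2R,3S)-3-hydroxy-2,6-dimethylhept-5-enoyl]-1,3-oxazolidin-2-one | C[C@@H](C(=O)N1[C@H](Cc2ccccc2)COC1=O)[C@@H](O)CC=C(C)C | intermediate
6 | (2R,3S)-3-hydroxy-N-methoxy-N,2,6-trimethylhept-5-enamide | C[C@@H](C(=O)N(C)OC)[C@@H](O)CC=C(C)C | intermediate
7 | (2R,3S)-3-[(tert-butyldimethylsilyl)oxy]-N-methoxy-N,2,6-trimethylhept-5-enamide | C[C@@H](C(=O)N(C)OC)[C@@H](O[Si](C)(C)C(C)(C)C)CC=C(C)C | intermediate
8 | methyl acetate | COC(C)=O | starting material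
9 | methyl (4R,5S)-5-[(tert-butyldimethylsilyl)oxy]-4,8-dimethyl-3-oxonon-7-enoate | C[C@@H](C(=O)CC(=O)OC)[C@@H](O[Si](C)(C)C(C)(C)C)CC=C(C)C | intermediate
10 | benzyl 3-bromopropyl ether | BrCCCOCc1ccccc1 | starting material
11 | methyl (4R,5S)-2-[3-(benzyloxy)propyl]-5-[(tert-butyldimethylsilyl)oxy]-4,8-dimethyl-3-oxonon-7-enoate (C11 epimers) | C[C@@H](C(=O)C(CCCOCc1ccccc1)C(=O)OC)[C@@H](O[Si](C)(C)C(C)(C)C)CC=C(C)C | intermediate
12 | (3aR,5S,6R,7aR)-7a-[3-(benzyloxy)propyl]-5-[(tert-butyldimethylsilyl)oxy]-3,3,6-trimethylhexahydro-2-benzofuran-1,7-dione (C1 methyl trans to O4) | C[C@@H]1[C@@H](O[Si](C)(C)C(C)(C)C)C[C@H]2C(C)(C)OC(=O)[C@@]2(CCCOCc2ccccc2)C1=O | intermediate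
13 | lithium enolate of 12 (C2=C18) | CC1=C(O[Li])[C@]2(CCCOCc3ccccc3)C(=O)OC(C)(C)[C@@H]2C[C@@H]1O[Si](C)(C)C(C)(C)C | intermediate (not isolated)
14 | (3aR,5S,6S,7aR)-7a-[3-(benzyloxy)propyl]-5-[(tert-butyldimethylsilyl)oxy]-3,3,6-trimethylhexahydro-2-benzofuran-1,7-dione (C1 methyl cis to O4) | C[C@H]1[C@@H](O[Si](C)(C)C(C)(C)C)C[C@H]2C(C)(C)OC(=O)[C@@]2(CCCOCc2ccccc2)C1=O | intermediate
15 | 3-bromo-2-methylprop-1-ene | CC(=C)CBr | starting material
16 | tertiary alcohol with γ-lactone (C18 bears OH on the upper face and the 2-methylallyl group) | C[C@H]1[C@@H](O[Si](C)(C)C(C)(C)C)C[C@H]2C(C)(C)OC(=O)[C@@]2(CCCOCc2ccccc2)[C@]1(O)CC(C)=C | intermediate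
17 | triol (C17–OH, C7–OH, C18–OH) | C[C@H]1[C@@H](O[Si](C)(C)C(C)(C)C)C[C@@H](C(C)(C)O)[C@](CO)(CCCOCc2ccccc2)[C@]1(O)CC(C)=C | intermediate
18 | C17 benzyl ether of 17 | C[C@H]1[C@@H](O[Si](C)(C)C(C)(C)C)C[C@@H](C(C)(C)O)[C@](COCc2ccccc2)(CCCOCc2ccccc2)[C@]1(O)CC(C)=C | intermediate
19 | B-alkyl-9-borabicyclo[3.3.1]nonane from 18 | C[C@H]1[C@@H](O[Si](C)(C)C(C)(C)C)C[C@@H](C(C)(C)O)[C@](COCc2ccccc2)(CCCOCc2ccccc2)[C@]1(O)CC(C)CB1C2CCCC1CCC2 | intermediate (not isolated)
20 | diol with CH2–CH(CH3)–CH2OH on C18 (C20 epimers) | C[C@H]1[C@@H](O[Si](C)(C)C(C)(C)C)C[C@@H](C(C)(C)O)[C@](COCc2ccccc2)(CCCOCc2ccccc2)[C@]1(O)CC(C)CO | intermediate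
21 | spiro lactol (C31 at aldehyde level) | C[C@H]1[C@@H](O[Si](C)(C)C(C)(C)C)C[C@@H](C(C)(C)O)[C@](COCc2ccccc2)(CCCOCc2ccccc2)[C@]12CC(C)C(O)O2 | intermediate (not isolated)
22 | α-methyl spiro γ-lactone, C7–OH free (C20 epimers) | C[C@H]1[C@@H](O[Si](C)(C)C(C)(C)C)C[C@@H](C(C)(C)O)[C@](COCc2ccccc2)(CCCOCc2ccccc2)[C@]12CC(C)C(=O)O2 | intermediate
23 | C7 triethylsilyl ether of 22 | C[C@H]1[C@@H](O[Si](C)(C)C(C)(C)C)C[C@@H](C(C)(C)O[Si](CC)(CC)CC)[C@](COCc2ccccc2)(CCCOCc2ccccc2)[C@]12CC(C)C(=O)O2 | intermediate
24 | methyl (E)-but-2-enoate | C/C=C/C(=O)OC | starting material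
25 | lithium enolate of 23 | C[C@H]1[C@@H](O[Si](C)(C)C(C)(C)C)C[C@@H](C(C)(C)O[Si](CC)(CC)CC)[C@](COCc2ccccc2)(CCCOCc2ccccc2)[C@]12CC(C)=C(O[Li])O2 | intermediate (not isolated)
26 | Michael adduct (C20 quaternary; C22 set) | C[C@H]1[C@@H](O[Si](C)(C)C(C)(C)C)C[C@@H](C(C)(C)O[Si](CC)(CC)CC)[C@](COCc2ccccc2)(CCCOCc2ccccc2)[C@]12C[C@](C)([C@@H](C)CC(=O)OC)C(=O)O2 | intermediate
27 | 2-methylprop-2-enal | CC(=C)C=O | starting material
28 | dicyclohexylboron (E)-enolate of 26 | C[C@H]1[C@@H](O[Si](C)(C)C(C)(C)C)C[C@@H](C(C)(C)O[Si](CC)(CC)CC)[C@](COCc2ccccc2)(CCCOCc2ccccc2)[C@]12C[C@](C)([C@@H](C)/C=C(\OC)OB(C3CCCCC3)C3CCCCC3)C(=O)O2 | intermediate (not isolated)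
29 | anti-aldol adduct (C24, C33 set) | C[C@H]1[C@@H](O[Si](C)(C)C(C)(C)C)C[C@@H](C(C)(C)O[Si](CC)(CC)CC)[C@](COCc2ccccc2)(CCCOCc2ccccc2)[C@]12C[C@](C)([C@@H](C)[C@@H](C(=O)OC)[C@H](O)C(C)=C)C(=O)O2 | intermediate
30 | ozonide of 29 (1,2,4-trioxolane at C28) | C[C@H]1[C@@H](O[Si](C)(C)C(C)(C)C)C[C@@H](C(C)(C)O[Si](CC)(CC)CC)[C@](COCc2ccccc2)(CCCOCc2ccccc2)[C@]12C[C@](C)([C@@H](C)[C@@H](C(=O)OC)[C@H](O)C3(C)OCOO3)C(=O)O2 | intermediate (not isolated)
31 | ketol (C33–OH, C28 methyl ketone, C25 methyl ester, C31 spiro lactone) | C[C@H]1[C@@H](O[Si](C)(C)C(C)(C)C)C[C@@H](C(C)(C)O[Si](CC)(CC)CC)[C@](COCc2ccccc2)(CCCOCc2ccccc2)[C@]12C[C@](C)([C@@H](C)[C@@H](C(=O)OC)[C@H](O)C(C)=O)C(=O)O2 | intermediate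
32 | hemiorthoester (pyran closed; C31–OH) | C[C@H]1[C@@H](O[Si](C)(C)C(C)(C)C)C[C@@H](C(C)(C)O[Si](CC)(CC)CC)[C@](COCc2ccccc2)(CCCOCc2ccccc2)[C@]12C[C@]1(C)[C@@H](C)[C@@H](C(=O)OC)[C@@H](C(C)=O)O[C@]1(O)O2 | intermediate (not isolated)
33 | hydroxy ketal (dioxolane closed; C28–OH) | C[C@H]1[C@@H](O[Si](C)(C)C(C)(C)C)C[C@@H](C(C)(C)O[Si](CC)(CC)CC)[C@](COCc2ccccc2)(CCCOCc2ccccc2)[C@]12C[C@]1(C)[C@@H](C)[C@@H](C(=O)OC)[C@@H]3O[C@]1(O[C@]3(C)O)O2 | intermediate (not isolated)
34 | cage bis(benzyl ether) | C[C@H]1[C@@H](O[Si](C)(C)C(C)(C)C)C[C@@H](C(C)(C)O[Si](CC)(CC)CC)[C@](COCc2ccccc2)(CCCOCc2ccccc2)[C@]12C[C@]1(C)[C@@H](C)[C@H]3C(=O)O[C@@]4(C)O[C@@]1(O[C@@H]34)O2 | intermediate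
35 | cage diol (C14–OH, C17–OH) | C[C@H]1[C@@H](O[Si](C)(C)C(C)(C)C)C[C@@H](C(C)(C)O[Si](CC)(CC)CC)[C@](CO)(CCCO)[C@]12C[C@]1(C)[C@@H](C)[C@H]3C(=O)O[C@@]4(C)O[C@@]1(O[C@@H]34)O2 | intermediate
36 | δ-lactol (C14 at aldehyde level) | C[C@H]1[C@@H](O[Si](C)(C)C(C)(C)C)C[C@@H](C(C)(C)O[Si](CC)(CC)CC)[C@]2(CCC(O)OC2)[C@]12C[C@]1(C)[C@@H](C)[C@H]3C(=O)O[C@@]4(C)O[C@@]1(O[C@@H]34)O2 | intermediate (not isolated)
37 | 3-O-TBS 7-O-TES ether of chermebilaene B | C[C@H]1[C@@H](O[Si](C)(C)C(C)(C)C)C[C@@H](C(C)(C)O[Si](CC)(CC)CC)[C@]2(CCC(=O)OC2)[C@]12C[C@]1(C)[C@@H](C)[C@H]3C(=O)O[C@@]4(C)O[C@@]1(O[C@@H]34)O2 | intermediate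
38 | chermebilaene B | C[C@H]1[C@@H](O)C[C@@H](C(C)(C)O)[C@]2(CCC(=O)OC2)[C@]12C[C@]1(C)[C@@H](C)[C@H]3C(=O)O[C@@]4(C)O[C@@]1(O[C@@H]34)O2 | target

## Step count and least certain steps

Total: 21 steps. Longest linear sequence: 21 steps (1 to 38); compounds 3, 8, 10, 15, 24 and 27 are purchased.

**Step 7 (key step).** The most likely failure is loss of the C7 cation by deprotonation or acetate capture before the C17 ester closes on it; partial cleavage of the silyl ether in warm acetic acid and incomplete preference for the ester-axial orientation at C11 are further risks. Fallback: from 11, the cyclisation is run with Mn(OAc)3 and Cu(OAc)2, so that the C7 radical is intercepted by divalent copper and leaves as the alkene, the isopropenyl keto ester F1. F1 is then treated with a sulfonic acid resin in CH2Cl2; protonation of the alkene regenerates the C7 cation in a medium free of acetate, the cis ester closes with loss of methanol, and the route is rejoined at 12.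

**Step 18.** Every event before the last is reversible, so the sequence may stall at a hemiorthoester or hemiketal stage, or the β-hydroxy ester may lose water under acid. Fallback: from 26, the aldol reaction of step 16 is run with 2,2-dimethoxypropanal F10 (prepared separately by half-reduction of its methyl ester with i-Bu2AlH) in place of 27, which gives the ketal aldol adduct F11. With catalytic Me3SiOTf in CH2Cl2 the dimethyl ketal ionises to an oxocarbenium ion at C28, so the C–O bonds at C28 are formed by cation capture (first by the C31 hydroxyl of the hemiorthoester, then by the ester carbonyl with loss of its methyl group) rather than by reversible hemiketalisation. The route is rejoined at 34.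

**Step 15.** The likely failures are poor relative topicity at C22, because the tetrasubstituted enolate crowds the position that the C23 methyl must take, and attack on the wrong face of the lactone enolate. Fallback: from 23, the enolate is silylated (LiN(i-Pr)2, TBSCl) to the silyl ketene acetal F4. F4 is allylated with (E)-but-2-enyl methyl carbonate under [Ir(cod)Cl]2 and a chiral phosphoramidite ligand, which attacks the substituted allyl terminus and sets C22 by the ligand, giving the vinyl lactone F5. Hydroboration–oxidation gives the primary alcohol F6, and oxidation in methanol with pyridinium dichromate, (C5H5NH)2Cr2O7, in DMF returns the methyl ester 26.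

**Step 8.** The likely failures are incomplete facial discrimination in the protonation, β-elimination of the silyloxy group from the enolate, and return of the axial methyl epimer to the more stable one during handling. Fallback: from 12, the enolate 13 is selenenylated with PhSeBr to the α-phenylselanyl ketone F2. Oxidation with H2O2 and syn-elimination of the selenoxide toward the methyl group (elimination toward the oxygen-bearing C3 is disfavoured) gives the exocyclic enone F3. Hydrogenation with (Ph3P)3RhCl in benzene delivers hydrogen to the convex lower face and rejoins the route at 14.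

**Step 16.** The likely failures are slow soft enolisation of the β-branched ester and erosion of the anti selectivity. Fallback: from 26, saponification (LiOH, then acidification, which recloses any opened spiro lactone) gives the acid F7, and mixed-anhydride coupling with lithiated (S)-4-benzyl-1,3-oxazolidin-2-one gives the imide F8. The MgCl2-catalysed anti-aldol reaction (Et3N, Me3SiCl, EtOAc) with 27, followed by acidic removal of the silyl group, gives the anti-aldol imide F9; auxiliary control reinforces the substrate bias. Methanolysis with MeOMgBr rejoins the route at 29.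

## Further compounds

F1 | step 7 | isopropenyl keto ester (ring A closed, C6 bears C(CH3)=CH2, C11 bears CO2Me) | C[C@@H]1[C@@H](O[Si](C)(C)C(C)(C)C)C[C@@H](C(C)=C)[C@@](CCCOCc2ccccc2)(C(=O)OC)C1=O
F2 | step 8 | α-phenylselanyl ketone (C2 bears CH3 and SePh) | CC1([Se]c2ccccc2)[C@@H](O[Si](C)(C)C(C)(C)C)C[C@H]2C(C)(C)OC(=O)[C@@]2(CCCOCc2ccccc2)C1=O
F3 | step 8 | exocyclic enone (C2=CH2) | C=C1[C@@H](O[Si](C)(C)C(C)(C)C)C[C@H]2C(C)(C)OC(=O)[C@@]2(CCCOCc2ccccc2)C1=O
F4 | step 15 | tert-butyldimethylsilyl ketene acetal of 23 | C[C@H]1[C@@H](O[Si](C)(C)C(C)(C)C)C[C@@H](C(C)(C)O[Si](CC)(CC)CC)[C@](COCc2ccccc2)(CCCOCc2ccccc2)[C@]12CC(C)=C(O[Si](C)(C)C(C)(C)C)O2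
F5 | step 15 | vinyl lactone (C20 bears CH3 and CH(CH3)CH=CH2) | C[C@H]1[C@@H](O[Si](C)(C)C(C)(C)C)C[C@@H](C(C)(C)O[Si](CC)(CC)CC)[C@](COCc2ccccc2)(CCCOCc2ccccc2)[C@]12C[C@](C)([C@@H](C)C=C)C(=O)O2
F6 | step 15 | primary alcohol (C25–OH) | C[C@H]1[C@@H](O[Si](C)(C)C(C)(C)C)C[C@@H](C(C)(C)O[Si](CC)(CC)CC)[C@](COCc2ccccc2)(CCCOCc2ccccc2)[C@]12C[C@](C)([C@@H](C)CCO)C(=O)O2
F7 | step 16 | C25 carboxylic acid | C[C@H]1[C@@H](O[Si](C)(C)C(C)(C)C)C[C@@H](C(C)(C)O[Si](CC)(CC)CC)[C@](COCc2ccccc2)(CCCOCc2ccccc2)[C@]12C[C@](C)([C@@H](C)CC(=O)O)C(=O)O2
F8 | step 16 | N-acyl (S)-4-benzyl-oxazolidinone | C[C@H]1[C@@H](O[Si](C)(C)C(C)(C)C)C[C@@H](C(C)(C)O[Si](CC)(CC)CC)[C@](COCc2ccccc2)(CCCOCc2ccccc2)[C@]12C[C@](C)([C@@H](C)CC(=O)N3[C@@H](Cc4ccccc4)COC3=O)C(=O)O2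
F9 | step 16 | anti-aldol imide | C[C@H]1[C@@H](O[Si](C)(C)C(C)(C)C)C[C@@H](C(C)(C)O[Si](CC)(CC)CC)[C@](COCc2ccccc2)(CCCOCc2ccccc2)[C@]12C[C@](C)([C@@H](C)[C@@H](C(=O)N3[C@@H](Cc4ccccc4)COC3=O)[C@H](O)C(C)=C)C(=O)O2
F10 | step 18 | 2,2-dimethoxypropanal | CC(OC)(OC)C=O
F11 | step 18 | ketal aldol adduct (C28 as dimethyl ketal) | C[C@H]1[C@@H](O[Si](C)(C)C(C)(C)C)C[C@@H](C(C)(C)O[Si](CC)(CC)CC)[C@](COCc2ccccc2)(CCCOCc2ccccc2)[C@]12C[C@](C)([C@@H](C)[C@@H](C(=O)OC)[C@H](O)C(C)(OC)OC)C(=O)O2
A1 | alternative 1 | mixed methyl orthoester with tetrahydrofuran and tetrahydropyran closed | C[C@H]1[C@@H](O[Si](C)(C)C(C)(C)C)C[C@@H](C(C)(C)O[Si](CC)(CC)CC)[C@]2(CCC(=O)OC2)[C@]12C[C@]1(C)[C@@H](C)[C@@H](C(=O)OC(C)(C)C)[C@@H](C(C)=O)O[C@]1(OC)O2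
A2 | alternative 2 | 2-methylcyclohex-2-enone with C6 and quaternary C11 set | CC1=CC[C@@H](C(C)(C)O[Si](CC)(CC)CC)[C@@](CCCOCc2ccccc2)(C(=O)OC)C1=O
A3 | alternative 3 | bis-silyl ether of chermebilaene B (same structure as 37) | C[C@H]1[C@@H](O[Si](C)(C)C(C)(C)C)C[C@@H](C(C)(C)O[Si](CC)(CC)CC)[C@]2(CCC(=O)OC2)[C@]12C[C@]1(C)[C@@H](C)[C@H]3C(=O)O[C@@]4(C)O[C@@]1(O[C@@H]34)O2
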